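**Assumption:** the target is read from the SMILES as ring (1S,2R,3S,4S,6S), side-chain carbinol S, side-chain oxirane R, with three angelate, i.e. (2Z)-2-methylbut-2-enoate, esters; compounds 1, 2, 4, 7 and 10 are bought, and a one-pot sequence counts as one step.

## Retrosynthetic overview

1. Target 16 ⇐ Shi epoxidation of the prenyl alkene of tris-angelate 15 (side-chain oxirane, formed last) ⇐ double angeloylation of epoxy diol 14 ⇐ hydroxyl-directed epoxidation of cyclohexenediol 13 (ring oxirane, formed second).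
2. 13 ⇐ rhodium-catalysed anti-SN2′ opening of the oxygen bridge of 7-oxanorbornene 11, which gives the trans-diol and moves the alkene onto the methyl-bearing carbon.
3. 11 ⇐ Mitsunobu inversion with angelic acid of allylic alcohol 9 ⇐ methylenation of hydroxy ketone 8.
4. 8 ⇐ key step: dearomative, chelate-controlled Diels–Alder reaction of 3-methylfuran 7 with the chiral α′-hydroxy enone 6; this forms the six-membered carbocycle first, as an oxa-bridged bicycle, and sets its stereocentres.
5. 6 ⇐ methyl (R)-glycidate 1 + isobutenyl Grignard 2 + vinyl Grignard 4.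

## Route

**Step 1**
Reactants: 1 methyl (2R)-oxirane-2-carboxylate; 2 (2-methylprop-1-en-1-yl)magnesium bromide
Product: 3 methyl (2R)-2-hydroxy-5-methylhex-4-enoate
Conditions: 2 (1.3 equiv), CuI (10 mol %), THF, −40 → −20 °C; aq NH4Cl
Reagents that add atoms: none
Why: Copper-catalysed Grignard opening of the epoxide at its CH2 carbon (SN2) is faster than ester attack at low temperature, and the carbinol stereocentre is not touched, so it stays R.

**Step 2**
Reactants: 3 methyl (2R)-2-hydroxy-5-methylhex-4-enoate; 4 ethenylmagnesium bromide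
Product: 6 (4R)-4-hydroxy-7-methylocta-1,6-dien-3-one, via Weinreb amide 5 (not isolated)
Conditions: MeNH(OMe)·HCl (1.5 equiv), iPrMgCl (4.5 equiv), THF, −20 °C; then 4 (2.5 equiv), −20 → 0 °C; inverse quench into cold 1 M HCl; BHT, used at once
Reagents that add atoms: N,O-dimethylhydroxylamine hydrochloride, CNOC.Cl (its atoms stay only in intermediate 5)
Why: One-pot ester → Weinreb amide → ketone synthesis, in which the magnesium chelate of the tetrahedral adduct stops over-addition and the carbinol centre, masked as its alkoxide, is not enolised and stays R.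

**Step 3**
Reactants: 6 (4R)-4-hydroxy-7-methylocta-1,6-dien-3-one; 7 3-methylfuran
Product: 8 (2R)-2-hydroxy-5-methyl-1-[(1R,2R,4R)-5-methyl-7-oxabicyclo[2.2.1]hept-5-en-2-yl]hex-4-en-1-one (acyl group endo, trans to the oxygen bridge)
Conditions: 7 (4 equiv), Cu(OTf)2 (10 mol %), 2,2′-bipyridine (11 mol %), 4 Å MS, CH2Cl2, −60 → −40 °C; cold silica filtration, chromatography below room temperature
Reagents that add atoms: none
Why: Lewis-acid-catalysed Diels–Alder reaction that breaks the furan aromaticity: copper chelates the ketone and α′-hydroxyl of 6 in the s-cis form (Masamune-type dienophile), so the furan adds to the alkene face opposite the CH2-prenyl group of the R carbinol centre; it bonds from its most nucleophilic C2 to the enone β-carbon (methyl ends on the alkene carbon remote from the acyl-bearing carbon) and adds endo under kinetic control, which sets C1, C2 and C4 of the bicycle, and minor isomers are removed by chromatography.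

**Step 4**
Reactants: 8 (the hydroxy ketone from step 3)
Product: 9 (3R)-6-methyl-2-[(1R,2S,4R)-5-methyl-7-oxabicyclo[2.2.1]hept-5-en-2-yl]hepta-1,5-dien-3-ol
Conditions: pre-formed Zn/CH2Br2/TiCl4 reagent (3 equiv), THF–CH2Cl2, 0 °C → rt
Reagents that add atoms: dibromomethane, BrCBr
Why: Takai–Lombardo methylenation is non-basic, so the ketone α-carbon (β to the bridge oxygen) neither epimerises nor eliminates and the free hydroxyl only consumes reagent; no stereocentre is formed (the C2 descriptor changes from R to S only because the priorities change).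

**Step 5**
Reactants: 9 (the allylic alcohol from step 4); 10 angelic acid, (2Z)-2-methylbut-2-enoic acid
Product: 11 (3S)-6-methyl-2-[(1R,2S,4R)-5-methyl-7-oxabicyclo[2.2.1]hept-5-en-2-yl]hepta-1,5-dien-3-yl (2Z)-2-methylbut-2-enoate
Conditions: 10 (1.5 equiv), PPh3 (1.5 equiv), DIAD (1.5 equiv), toluene, −20 °C → rt
Reagents that add atoms: none
Why: Mitsunobu esterification, in which angelate displaces the oxyphosphonium group by SN2 and so inverts the carbinol carbon from R to S while installing the first angelate under neutral conditions that leave the Z double bond alone.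

**Step 6**
Reactants: 11 (the oxanorbornenyl angelate from step 5)
Product: 13 (3S)-2-[(1S,5S,6S)-5,6-dihydroxy-4-methylcyclohex-3-en-1-yl]-6-methylhepta-1,5-dien-3-yl (2Z)-2-methylbut-2-enoate, via monoacetate 12 (not isolated)
Conditions: [Rh(cod)Cl]2 (2.5 mol %), 1,1′-bis(diphenylphosphino)ferrocene (6 mol %), AcOH (5 equiv), Et3N (5 equiv), THF, 65 °C; then K2CO3 (0.2 equiv), MeOH, 0 °C
Reagents that add atoms: acetic acid, CC(=O)O
Why: Proposed new method: monovalent rhodium binds the strained alkene on the exo face, attacks its unsubstituted carbon and ionises the allylic bridgehead C–O bond next to the methyl-bearing carbon (SN2′-type oxidative addition); acetate then attacks the unsubstituted allyl terminus anti to rhodium, giving the trans-2-acetoxycyclohex-3-enol with the alkene on the methyl carbon, and this hydroxyl-flanked acetate is methanolysed in the same flask much faster than the hindered angelate; the closest known reaction is the rhodium-catalysed ring opening of oxabenzonorbornadienes and 7-oxanorbornenes with carboxylates and alcohols, which gives trans-1,2 products.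

**Step 7**
Reactants: 13 (the cyclohexenediol from step 6)
Product: 14 (3S)-2-[(1R,2R,3S,4S,6S)-2,3-dihydroxy-1-methyl-7-oxabicyclo[4.1.0]heptan-4-yl]-6-methylhepta-1,5-dien-3-yl (2Z)-2-methylbut-2-enoate
Conditions: VO(acac)2 (5 mol %), t-BuOOH (1.3 equiv, decane), CH2Cl2, 0 °C → rt
Reagents that add atoms: tert-butyl hydroperoxide, CC(C)(C)OO
Why: Hydroxyl-directed (Sharpless–Michaelson) epoxidation, in which the vanadate ester of the allylic ring hydroxyl delivers oxygen to the ring alkene on its own face (as with cis-carveol) and so gives the cis-epoxy alcohol, while the side-chain alkenes have no free hydroxyl nearby and do not react.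

**Step 8**
Reactants: 14 (the epoxy diol from step 7); 10 angelic acid
Product: 15 (1S,2R,3S,4S,6S)-1-methyl-4-[(3S)-6-methyl-3-{[(2Z)-2-methylbut-2-enoyl]oxy}hepta-1,5-dien-2-yl]-7-oxabicyclo[4.1.0]heptane-2,3-diyl bis[(2Z)-2-methylbut-2-enoate]
Conditions: 10 (4 equiv), 2,4,6-trichlorobenzoyl chloride (4 equiv), Et3N (5 equiv), toluene, rt; then 14, toluene, 80 °C
Reagents that add atoms: none
Why: Yamaguchi-type acylation through the angelic 2,4,6-trichlorobenzoic mixed anhydride without a nucleophilic catalyst esterifies both hindered secondary alcohols with retention and without Z → E isomerisation; the ring epoxide is cis to its neighbouring oxygen and so cannot undergo Payne rearrangement.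

**Step 9**
Reactants: 15 (the tris-angelate from step 8)
Product: 16 (1S,2R,3S,4S,6S)-4-[(3S)-4-[(2R)-3,3-dimethyloxiran-2-yl]-3-{[(2Z)-2-methylbut-2-enoyl]oxy}but-1-en-2-yl]-1-methyl-7-oxabicyclo[4.1.0]heptane-2,3-diyl bis[(2Z)-2-methylbut-2-enoate] (target)
Conditions: 1,2:4,5-di-O-isopropylidene-β-D-erythro-2,3-hexodiulo-2,6-pyranose (D-fructose-derived Shi ketone, 0.3 equiv), Oxone (2KHSO5·KHSO4·K2SO4), K2CO3, Bu4NHSO4, Na2B4O7/Na2EDTA buffer, MeCN–CH2(OMe)2–H2O, 0 °C
Reagents that add atoms: Oxone (potassium peroxymonosulfate), [K+].[O-]S(=O)(=O)OO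
Why: Shi asymmetric epoxidation, in which the chiral dioxirane reacts only with the electron-rich trisubstituted prenyl alkene (the 1,1-disubstituted allylic-ester alkene and the angelate alkenes are electron-poor) through the spiro transition state that gives the (R)-3-alkyl-2,2-dimethyloxirane.

## Compound list

1 | methyl (2R)-oxirane-2-carboxylate (methyl (R)-glycidate) | COC(=O)[C@H]1CO1 | starting material
2 | (2-methylprop-1-en-1-yl)magnesium bromide | CC(C)=C[Mg]Br | starting material
3 | methyl (2R)-2-hydroxy-5-methylhex-4-enoate | COC(=O)[C@H](O)CC=C(C)C | intermediate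
4 | ethenylmagnesium bromide | C=C[Mg]Br | starting material
5 | (2R)-2-hydroxy-N-methoxy-N,5-dimethylhex-4-enamide | CON(C)C(=O)[C@H](O)CC=C(C)C | intermediate
6 | (4R)-4-hydroxy-7-methylocta-1,6-dien-3-one | C=CC(=O)[C@H](O)CC=C(C)C | intermediate
7 | 3-methylfuran | Cc1ccoc1 | starting material
8 | (2R)-2-hydroxy-5-methyl-1-[(1R,2R,4R)-5-methyl-7-oxabicyclo[2.2.1]hept-5-en-2-yl]hex-4-en-1-one (endo acyl) | O=C([C@H](O)CC=C(C)C)[C@@H]1C[C@@H]2C(C)=C[C@H]1O2 | intermediate
9 | (3R)-6-methyl-2-[(1R,2S,4R)-5-methyl-7-oxabicyclo[2.2.1]hept-5-en-2-yl]hepta-1,5-dien-3-ol | C=C([C@H](O)CC=C(C)C)[C@@H]1C[C@@H]2C(C)=C[C@H]1O2 | intermediate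
10 | angelic acid, (2Z)-2-methylbut-2-enoic acid | C/C=C(/C)C(=O)O | starting material
11 | (3S)-6-methyl-2-[(1R,2S,4R)-5-methyl-7-oxabicyclo[2.2.1]hept-5-en-2-yl]hepta-1,5-dien-3-yl (2Z)-2-methylbut-2-enoate | C=C([C@H](CC=C(C)C)OC(=O)/C(C)=C\C)[C@@H]1C[C@@H]2C(C)=C[C@H]1O2 | intermediate
12 | (3S)-2-[(1S,5S,6S)-5-acetoxy-6-hydroxy-4-methylcyclohex-3-en-1-yl]-6-methylhepta-1,5-dien-3-yl (2Z)-2-methylbut-2-enoate | C=C([C@H](CC=C(C)C)OC(=O)/C(C)=C\C)[C@@H]1CC=C(C)[C@H](OC(C)=O)[C@H]1O | intermediate
13 | (3S)-2-[(1S,5S,6S)-5,6-dihydroxy-4-methylcyclohex-3-en-1-yl]-6-methylhepta-1,5-dien-3-yl (2Z)-2-methylbut-2-enoate | C=C([C@H](CC=C(C)C)OC(=O)/C(C)=C\C)[C@@H]1CC=C(C)[C@H](O)[C@H]1O | intermediate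
14 | (3S)-2-[(1R,2R,3S,4S,6S)-2,3-dihydroxy-1-methyl-7-oxabicyclo[4.1.0]heptan-4-yl]-6-methylhepta-1,5-dien-3-yl (2Z)-2-methylbut-2-enoate | C=C([C@H](CC=C(C)C)OC(=O)/C(C)=C\C)[C@@H]1C[C@@H]2O[C@]2(C)[C@H](O)[C@H]1O | intermediate
15 | (1S,2R,3S,4S,6S)-1-methyl-4-[(3S)-6-methyl-3-{[(2Z)-2-methylbut-2-enoyl]oxy}hepta-1,5-dien-2-yl]-7-oxabicyclo[4.1.0]heptane-2,3-diyl bis[(2Z)-2-methylbut-2-enoate] | C=C([C@H](CC=C(C)C)OC(=O)/C(C)=C\C)[C@@H]1C[C@@H]2O[C@]2(C)[C@H](OC(=O)/C(C)=C\C)[C@H]1OC(=O)/C(C)=C\C | intermediate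
16 | (1S,2R,3S,4S,6S)-4-[(3S)-4-[(2R)-3,3-dimethyloxiran-2-yl]-3-{[(2Z)-2-methylbut-2-enoyl]oxy}but-1-en-2-yl]-1-methyl-7-oxabicyclo[4.1.0]heptane-2,3-diyl bis[(2Z)-2-methylbut-2-enoate] | C=C([C@H](C[C@H]1OC1(C)C)OC(=O)/C(C)=C\C)[C@@H]1C[C@@H]2O[C@]2(C)[C@H](OC(=O)/C(C)=C\C)[C@H]1OC(=O)/C(C)=C\C | target

## Step count and risks

Total steps: 9. Longest linear sequence: 9 (1 → 16).

**Step 3 (Diels–Alder).** The risks are Friedel–Crafts-type conjugate alkylation of the electron-rich furan instead of cycloaddition, and only moderate endo, regio- and facial selectivity. The fallback sets out from 7 and comes back at 9. 7 is combined with commercial 3-acryloyl-1,3-oxazolidin-2-one under [Cu(L)](SbF6)2 catalysis, L = 2,2′-isopropylidenebis(4-tert-butyl-2-oxazoline), in CH2Cl2 at −78 °C, using the ligand enantiomer that gives the 1R,2R,4R adduct; enantioselective furan cycloaddition is established for this two-point-binding dienophile. This gives the endo imide adduct F1. AlMe3/MeNH(OMe)·HCl converts it into the Weinreb amide F2, MeMgBr into the methyl ketone F3, and KHMDS/PhNTf2 (THF, −78 °C) into the terminal enol triflate F4. Nozaki–Hiyama–Kishi coupling (CrCl2, NiCl2 1 mol %, DMF) of F4 with 4-methylpent-3-enal F5, made by Dess–Martin oxidation of commercial 4-methylpent-3-en-1-ol and used at once, gives 9 together with its carbinol epimer F6. 9 re-enters at step 5; F6 is esterified with retention (10, 2,4,6-trichlorobenzoyl chloride, Et3N, toluene) and gives the same ester 11.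

**Step 6 (rhodium ring opening).** The risks are that the trisubstituted alkene slows the catalyst, or that the other bridgehead C–O bond ionises. The fallback sets out from 11 and comes back at 13. CuCl (5 mol %), 4,5-bis(diphenylphosphino)-9,9-dimethylxanthene, NaOtBu, B2pin2 (1.05 equiv) and MeOH in THF effect syn exo borylcupration, which puts boron on the unsubstituted alkene carbon and copper on the methyl-bearing one. Syn β-alkoxide elimination then opens the bridge to the cis-hydroxy boronate F9, so the regiochemistry is fixed by the addition step and not by an allyl intermediate. Oxidation with NaBO3·4H2O in the same flask gives the cis-diol F10, the C5 epimer of 13. MnO2 oxidises only its allylic hydroxyl to the hydroxy enone F11, and Luche reduction (NaBH4, CeCl3·7H2O, MeOH, −78 °C; axial hydride delivery as in carvone → cis-carveol) gives 13.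

**Step 5 (Mitsunobu with angelic acid).** The risks are SN2′ attack at the terminal methylene, elimination, or partial Z → E isomerisation. The fallback sets out from 9 and comes back at 11. Dess–Martin periodinane oxidises 9 to the cross-conjugated enone F7. Reduction with (R)-1-methyl-3,3-diphenyltetrahydro-1H,3H-pyrrolo[1,2-c][1,3,2]oxazaborole and catecholborane (toluene, −78 °C), in which the alkenyl group acts as the large substituent, gives the (3S)-alcohol F8 (the same compound as F6). Esterification with 10 through the 2,4,6-trichlorobenzoyl mixed anhydride (retention) gives 11.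

## Further compounds

F1 | step 3 | 3-[(1R,2R,4R)-5-methyl-7-oxabicyclo[2.2.1]hept-5-ene-2-carbonyl]-1,3-oxazolidin-2-one (endo) | O=C(N1CCOC1=O)[C@@H]1C[C@@H]2C(C)=C[C@H]1O2
F2 | step 3 | (1R,2R,4R)-N-methoxy-N,5-dimethyl-7-oxabicyclo[2.2.1]hept-5-ene-2-carboxamide | CON(C)C(=O)[C@@H]1C[C@@H]2C(C)=C[C@H]1O2
F3 | step 3 | 1-[(1R,2R,4R)-5-methyl-7-oxabicyclo[2.2.1]hept-5-en-2-yl]ethan-1-one | CC(=O)[C@@H]1C[C@@H]2C(C)=C[C@H]1O2
F4 | step 3 | 1-[(1R,2R,4R)-5-methyl-7-oxabicyclo[2.2.1]hept-5-en-2-yl]ethenyl trifluoromethanesulfonate | C=C(OS(=O)(=O)C(F)(F)F)[C@@H]1C[C@@H]2C(C)=C[C@H]1O2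
F5 | step 3 | 4-methylpent-3-enal | CC(C)=CCC=O
F6 | step 3 | (3S)-6-methyl-2-[(1R,2S,4R)-5-methyl-7-oxabicyclo[2.2.1]hept-5-en-2-yl]hepta-1,5-dien-3-ol | C=C([C@@H](O)CC=C(C)C)[C@@H]1C[C@@H]2C(C)=C[C@H]1O2
F7 | step 5 | 6-methyl-2-[(1R,2S,4R)-5-methyl-7-oxabicyclo[2.2.1]hept-5-en-2-yl]hepta-1,5-dien-3-one | C=C(C(=O)CC=C(C)C)[C@@H]1C[C@@H]2C(C)=C[C@H]1O2
F8 | step 5 | (3S)-6-methyl-2-[(1R,2S,4R)-5-methyl-7-oxabicyclo[2.2.1]hept-5-en-2-yl]hepta-1,5-dien-3-ol (same compound as F6) | C=C([C@@H](O)CC=C(C)C)[C@@H]1C[C@@H]2C(C)=C[C@H]1O2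
F9 | step 6 | cis-hydroxy boronate: C5 epimer of 13 with 4,4,5,5-tetramethyl-1,3,2-dioxaborolan-2-yl in place of the C5 hydroxyl, cis to the C6 hydroxyl | C=C([C@H](CC=C(C)C)OC(=O)/C(C)=C\C)[C@@H]1CC=C(C)[C@@H](B2OC(C)(C)C(C)(C)O2)[C@H]1O
F10 | step 6 | (3S)-2-[(1S,5R,6S)-5,6-dihydroxy-4-methylcyclohex-3-en-1-yl]-6-methylhepta-1,5-dien-3-yl (2Z)-2-methylbut-2-enoate (cis-diol) | C=C([C@H](CC=C(C)C)OC(=O)/C(C)=C\C)[C@@H]1CC=C(C)[C@@H](O)[C@H]1O
F11 | step 6 | (3S)-2-[(1S,6S)-6-hydroxy-4-methyl-5-oxocyclohex-3-en-1-yl]-6-methylhepta-1,5-dien-3-yl (2Z)-2-methylbut-2-enoate | C=C([C@H](CC=C(C)C)OC(=O)/C(C)=C\C)[C@@H]1CC=C(C)C(=O)[C@H]1O
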